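**Retrosynthetic overview**
1. Target 27 ⇒ O‑methyl ylidene tetronate 26 (thiolate O‑demethylation) ⇒ aldehyde 22 + 4‑methoxy‑3‑methylfuran‑2(5H)‑one 20 (aldol, then E1cB to the Z‑ylidene).
2. 22 ⇒ C2‑symmetric (2S,6S)‑2,6‑dimethylheptanedial 9 + allylic tributylphosphonium salt 18 (E‑selective mono‑Wittig; the two CHO groups of 9 are homotopic).
3. 9 ⇒ diol 8 ⇒ nitro diol 7 ⇒ two propanal + C3 linchpin 2 (two‑directional enamine Michael/E1cB/Michael; sets both stereocentres in one step).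
4. 18 ⇒ pent‑1‑en‑4‑yne (carboalumination/hydroxymethylation) + 3‑bromofuran (B‑alkyl Suzuki).
5. Rings: the furan and the butenolide are bought intact; no ring is formed in the route.

Assumption: 2‑nitropropane‑1,3‑diol, pent‑1‑en‑4‑yne and 3‑methyltetronic acid are taken as catalogue chemicals.

**Step 1**
Reactants: 1 2‑nitropropane‑1,3‑diol
Product: 2 2‑nitropropane‑1,3‑diyl diacetate
Conditions: Ac2O (2.5 equiv), H2SO4 (cat.), 0 °C → rt
Reagents that add atoms: acetic anhydride CC(=O)OC(C)=O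
Why: Acid‑catalysed O‑acetylation (esterification) under non‑basic conditions, so the β‑acetoxy nitro compound does not eliminate prematurely.

**Step 2**
Reactants: 2 2‑nitropropane‑1,3‑diyl diacetate; 3 propanal
Product: 7 (2S,6S)-2,6-dimethyl-4-nitroheptane-1,7-diol, via 2-nitroallyl acetate 4 (not isolated), via nitroalkene aldehyde 5 (not isolated), via nitro dialdehyde 6 (not isolated)
Conditions: 3 (6 equiv), (R)‑α,α‑diphenylprolinol TMS ether (15 mol %), N‑methylmorpholine (2.2 equiv), PhMe, 0 °C → rt; then EtOH, NaBH4, 0 °C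
Reagents that add atoms: none
Why: Proposed new method: N‑methylmorpholine releases 2‑nitroallyl acetate 4 slowly from 2 (E1cB); the anti‑(E)‑enamine of propanal adds through the face not shielded by the CPh2OTMS group to the CH2 terminus of 4, the nitronate expels acetate to give nitroalkene 5, and 5 accepts a second enamine in the same way, so both α‑stereocentres are set independently by the catalyst ((R)‑catalyst gives S at each centre, by the same facial model that gives 2R products from the (S)‑catalyst with nitroalkenes) and C4 is not stereogenic in the C2 isomer; in‑situ NaBH4 reduction then freezes the epimerisable aldehydes as diol 7; the closest known reactions are the diarylprolinol‑ether‑catalysed Michael addition of aldehydes to nitroethylene and the stoichiometric double coupling of preformed achiral enamines with 2‑nitroallyl esters, while a catalytic asymmetric two‑fold version has not been shown.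

**Step 3**
Reactants: 7 (2S,6S)‑2,6‑dimethyl‑4‑nitroheptane‑1,7‑diol
Product: 8 (2S,6S)-2,6-dimethylheptane-1,7-diol
Conditions: Bu3SnH (5 equiv), AIBN (0.4 equiv, in portions), PhMe, 110 °C
Reagents that add atoms: none
Why: Radical denitration (stannyl radical adds to the nitro group, C–N fragmentation, H‑transfer to the secondary C4 radical); the stereocentres are remote and untouched.

**Step 4**
Reactants: 8 (2S,6S)‑2,6‑dimethylheptane‑1,7‑diol
Product: 9 (2S,6S)-2,6-dimethylheptanedial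
Conditions: TEMPO (0.2 equiv), PhI(OAc)2 (2.4 equiv), CH2Cl2, rt
Reagents that add atoms: none
Why: TEMPO/oxoammonium oxidation of both primary alcohols under base‑free conditions, which stops at the aldehyde and does not epimerise the α‑methyl centres.

**Step 5**
Reactants: 10 pent‑1‑en‑4‑yne
Product: 13 (2E)-3-methylhexa-2,5-dien-1-ol, via vinylalane 11 (not isolated), via lithium alanate 12 (not isolated)
Conditions: Me3Al (2 equiv), Cp2ZrCl2 (0.25 equiv), CH2Cl2, 0 °C → rt; then n‑BuLi, THF, −78 → 0 °C; (CH2O)n, rt; aq HCl work‑up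
Reagents that add atoms: trimethylaluminium C[Al](C)C; formaldehyde (as paraformaldehyde) C=O
Why: Zr‑catalysed syn‑carboalumination of the terminal alkyne (Negishi) fixes the E‑trisubstituted alkene, and the alanate is hydroxymethylated with retention; the terminal alkene is inert under these conditions.

**Step 6**
Reactants: 13 (2E)‑3‑methylhexa‑2,5‑dien‑1‑ol; 14 3‑bromofuran
Product: 16 (2E)-6-(furan-3-yl)-3-methylhex-2-en-1-ol, via alkylborane 15 (not isolated)
Conditions: 9‑BBN (2.2 equiv), THF, 0 °C → rt; then 14 (1.2 equiv), PdCl2(dppf) (5 mol %), 3 M aq NaOH, THF/DMF, 60 °C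
Reagents that add atoms: none
Why: 9‑BBN hydroborates only the monosubstituted alkene (anti‑Markovnikov; the OH is carried as its borinate), and B‑alkyl Suzuki–Miyaura coupling joins the primary alkylborane to the furan C3.

**Step 7**
Reactants: 16 (2E)‑6‑(furan‑3‑yl)‑3‑methylhex‑2‑en‑1‑ol
Product: 18 tributyl[(2E)-6-(furan-3-yl)-3-methylhex-2-en-1-yl]phosphonium bromide, via allylic bromide 17 (not isolated)
Conditions: PBr3 (0.4 equiv), pyridine (cat.), Et2O, −20 → 0 °C; then PBu3 (1.1 equiv), MeCN, rt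
Reagents that add atoms: phosphorus tribromide BrP(Br)Br; tributylphosphine CCCCP(CCCC)CCCC
Why: Bromination of the primary allylic alcohol with retention of alkene geometry, then SN2 quaternisation of PBu3 at the primary carbon.

**Step 8**
Reactants: 19 3‑methyltetronic acid
Product: 20 4-methoxy-3-methylfuran-2(5H)-one
Conditions: Me2SO4, K2CO3, acetone, reflux
Reagents that add atoms: dimethyl sulfate COS(=O)(=O)OC
Why: O‑alkylation of the vinylogous acid at O4 with a hard methylating agent gives the methyl tetronate.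

**Step 9**
Reactants: 9 (2S,6S)‑2,6‑dimethylheptanedial; 18 tributyl[(2E)‑6‑(furan‑3‑yl)‑3‑methylhex‑2‑en‑1‑yl]phosphonium bromide
Product: 22 (2S,6S,7E,9E)-13-(furan-3-yl)-2,6,10-trimethyltrideca-7,9-dienal, via ylide 21 (not isolated)
Conditions: 18 (1 equiv), KHMDS (1 equiv), THF, −78 °C; ylide added to 9 (3 equiv), THF, −78 °C → rt; excess 9 recovered
Reagents that add atoms: none
Why: Wittig olefination with a semi‑stabilised allylic trialkylphosphonium ylide, which is E‑selective; the homotopic aldehydes of C2‑symmetric 9 give one mono‑olefination product, and excess 9 suppresses the bis‑adduct.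

**Step 10**
Reactants: 20 4‑methoxy‑3‑methylfuran‑2(5H)‑one; 22 (2S,6S,7E,9E)‑13‑(furan‑3‑yl)‑2,6,10‑trimethyltrideca‑7,9‑dienal
Product: 26 (5Z)-5-[(2S,6S,7E,9E)-13-(furan-3-yl)-2,6,10-trimethyltrideca-7,9-dien-1-ylidene]-4-methoxy-3-methylfuran-2(5H)-one, via lithium enolate 23 (not isolated), via lithium aldolate 24 (not isolated), via mesylate 25 (not isolated)
Conditions: 20 (1.3 equiv), LDA (1.25 equiv), THF, −78 °C; 22; then MsCl (1.5 equiv), −78 → 0 °C; DBU (3 equiv), rt
Reagents that add atoms: none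
Why: Vinylogous aldol addition of the C5‑lithiated tetronate, mesylation of the aldolate and DBU‑mediated E1cB elimination give the thermodynamically preferred Z‑ylidene (chain away from the 4‑OMe); the two transient carbinol stereocentres are erased and the α‑methyl centre is not acidic enough to epimerise.

**Step 11**
Reactants: 26 (5Z)‑5‑[(2S,6S,7E,9E)‑13‑(furan‑3‑yl)‑2,6,10‑trimethyltrideca‑7,9‑dien‑1‑ylidene]‑4‑methoxy‑3‑methylfuran‑2(5H)‑one
Product: 27 (5Z)-5-[(2S,6S,7E,9E)-13-(furan-3-yl)-2,6,10-trimethyltrideca-7,9-dien-1-ylidene]-4-hydroxy-3-methylfuran-2(5H)-one (CNP0389221.1)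
Conditions: NaSEt (3 equiv), DMF, 40 °C; then 1 M HCl work‑up
Reagents that add atoms: none
Why: SN2 O‑demethylation by thiolate with the tetronate (pKa ≈ 4) as leaving group, under non‑acidic conditions that spare the furan, the diene and the Z‑ylidene.

**Compound list**
1 | 2‑nitropropane‑1,3‑diol | OCC(CO)[N+](=O)[O-] | starting material
2 | 2‑nitropropane‑1,3‑diyl diacetate | CC(=O)OCC(COC(C)=O)[N+](=O)[O-] | intermediate
3 | propanal | CCC=O | starting material
4 | 2‑nitroallyl acetate (2‑nitroprop‑2‑en‑1‑yl acetate) | CC(=O)OCC(=C)[N+](=O)[O-] | intermediate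
5 | (2S)‑2‑methyl‑4‑nitropent‑4‑enal | O=C[C@@H](C)CC(=C)[N+](=O)[O-] | intermediate
6 | (2S,6S)‑2,6‑dimethyl‑4‑nitroheptanedial | O=C[C@@H](C)CC(C[C@H](C)C=O)[N+](=O)[O-] | intermediate
7 | (2S,6S)‑2,6‑dimethyl‑4‑nitroheptane‑1,7‑diol | OC[C@@H](C)CC(C[C@H](C)CO)[N+](=O)[O-] | intermediate
8 | (2S,6S)‑2,6‑dimethylheptane‑1,7‑diol | OC[C@@H](C)CCC[C@H](C)CO | intermediate
9 | (2S,6S)‑2,6‑dimethylheptanedial | O=C[C@@H](C)CCC[C@H](C)C=O | intermediate
10 | pent‑1‑en‑4‑yne | C=CCC#C | starting material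
11 | dimethyl[(1E)‑2‑methylpenta‑1,4‑dien‑1‑yl]alane | C[Al](C)/C=C(\C)CC=C | intermediate
12 | lithium butyl(dimethyl)[(1E)‑2‑methylpenta‑1,4‑dien‑1‑yl]alanate | [Li+].CCCC[Al-](C)(C)/C=C(\C)CC=C | intermediate
13 | (2E)‑3‑methylhexa‑2,5‑dien‑1‑ol | OC/C=C(\C)CC=C | intermediate
14 | 3‑bromofuran | Brc1ccoc1 | starting material
15 | 9‑[(4E)‑6‑(9‑borabicyclo[3.3.1]nonan‑9‑yloxy)‑4‑methylhex‑4‑en‑1‑yl]‑9‑borabicyclo[3.3.1]nonane | C/C(=C\COB1C2CCCC1CCC2)CCCB1C2CCCC1CCC2 | intermediate
16 | (2E)‑6‑(furan‑3‑yl)‑3‑methylhex‑2‑en‑1‑ol | OC/C=C(\C)CCCc1ccoc1 | intermediate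
17 | 3‑[(4E)‑6‑bromo‑4‑methylhex‑4‑en‑1‑yl]furan | BrC/C=C(\C)CCCc1ccoc1 | intermediate
18 | tributyl[(2E)‑6‑(furan‑3‑yl)‑3‑methylhex‑2‑en‑1‑yl]phosphonium bromide | [Br-].CCCC[P+](CCCC)(CCCC)C/C=C(\C)CCCc1ccoc1 | intermediate
19 | 3‑methyltetronic acid (4‑hydroxy‑3‑methylfuran‑2(5H)‑one) | CC1=C(O)COC1=O | starting material
20 | 4‑methoxy‑3‑methylfuran‑2(5H)‑one | COC1=C(C)C(=O)OC1 | intermediate
21 | tributyl[(2E)‑6‑(furan‑3‑yl)‑3‑methylhex‑2‑en‑1‑ylidene]phosphorane | CCCCP(CCCC)(CCCC)=C/C=C(\C)CCCc1ccoc1 | intermediate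
22 | (2S,6S,7E,9E)‑13‑(furan‑3‑yl)‑2,6,10‑trimethyltrideca‑7,9‑dienal | O=C[C@@H](C)CCC[C@H](C)/C=C/C=C(\C)CCCc1ccoc1 | intermediate
23 | lithium 4‑methoxy‑3‑methylfuran‑2‑olate | [Li]OC1=C(C)C(OC)=CO1 | intermediate
24 | lithium alkoxide of 5‑[(2S,6S,7E,9E)‑13‑(furan‑3‑yl)‑1‑hydroxy‑2,6,10‑trimethyltrideca‑7,9‑dien‑1‑yl]‑4‑methoxy‑3‑methylfuran‑2(5H)‑one (mixture at C5 and C1′) | COC1=C(C)C(=O)OC1C(O[Li])[C@@H](C)CCC[C@H](C)/C=C/C=C(\C)CCCc1ccoc1 | intermediate
25 | (2S,6S,7E,9E)‑13‑(furan‑3‑yl)‑1‑(3‑methoxy‑4‑methyl‑5‑oxo‑2,5‑dihydrofuran‑2‑yl)‑2,6,10‑trimethyltrideca‑7,9‑dien‑1‑yl methanesulfonate (mixture at C1 and the ring carbon) | COC1=C(C)C(=O)OC1C(OS(C)(=O)=O)[C@@H](C)CCC[C@H](C)/C=C/C=C(\C)CCCc1ccoc1 | intermediate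
26 | (5Z)‑5‑[(2S,6S,7E,9E)‑13‑(furan‑3‑yl)‑2,6,10‑trimethyltrideca‑7,9‑dien‑1‑ylidene]‑4‑methoxy‑3‑methylfuran‑2(5H)‑one | CC1=C(OC)/C(=C/[C@@H](C)CCC[C@H](C)/C=C/C=C(\C)CCCc2ccoc2)OC1=O | intermediate
27 | (5Z)‑5‑[(2S,6S,7E,9E)‑13‑(furan‑3‑yl)‑2,6,10‑trimethyltrideca‑7,9‑dien‑1‑ylidene]‑4‑hydroxy‑3‑methylfuran‑2(5H)‑one | CC1=C(O)/C(=C/[C@@H](C)CCC[C@H](C)/C=C/C=C(\C)CCCc2ccoc2)OC1=O | target

**Totals**
Total step count: 11. Longest linear sequence: 7 steps (steps 1, 2, 3, 4, 9, 10, 11).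

**Three steps most likely to fail**

Step 2 (the proposed new reaction). Risks are oligomerisation of the nitroalkenes, catalyst sequestration, and a few % of the meso (2R,6S) diastereomer that must be removed by recrystallising 7. The fallback uses the known photo‑organocatalytic formal α‑methylation of aldehydes. It does not set out from a numbered compound: compounds 1–7 are dropped and the starting material is purchased cycloheptene. Ozonolysis (O3, CH2Cl2, −78 °C; PPh3) gives heptanedial F1. F1 is alkylated at both α‑carbons with iodomethyl phenyl sulfone (3 equiv) under direct near‑UV excitation of the enamine formed with an (S)‑diarylprolinol silyl ether (20 mol %, 2,6‑lutidine), giving bis‑sulfone dialdehyde F2; in this pattern the sulfonylmethyl group enters where the methyl will sit, so the (S)‑catalyst gives the S centres. F2 is reduced in the same pot with NaBH4 to bis‑sulfone diol F3. Mg in MeOH then removes both phenylsulfonyl groups, and the fallback comes back to the route at diol 8.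

Step 3 (radical denitration of an unactivated secondary nitro group). Risk is incomplete conversion and tin contamination. The fallback sets out from nitro diol 7 and uses ionic chemistry: a Nef reaction (NaOMe, MeOH; then buffered aq TiCl3/NH4OAc) gives keto diol F4. Wolff–Kishner reduction (N2H4·H2O, KOH, diethylene glycol, 120 → 200 °C) through hydrazone F5 removes the carbonyl. The stereocentres are β to the ketone and cannot epimerise. The fallback comes back at diol 8.

Step 9 (statistical mono‑Wittig). Risks are E/Z erosion at the new alkene, bis‑olefination and α‑epimerisation of the dialdehyde. The fallback sets out from diol 8 and reverses the polarity of the olefination. Mitsunobu reaction with 1‑phenyl‑1H‑tetrazole‑5‑thiol (1 equiv; PPh3, DIAD, THF, 0 °C; diol recycled) gives hydroxy sulfide F6. Oxidation with (NH4)6Mo7O24/H2O2 in EtOH gives hydroxy sulfone F7. Allylic alcohol 16 is oxidised with MnO2 to enal F8. Julia–Kocienski olefination of F7 (KHMDS 2.1 equiv, DME, −60 °C, hydroxyl carried as its alkoxide) with F8 gives dienol F9; an alkyl PT‑sulfone with an enal is reliably E‑selective. Dess–Martin oxidation (NaHCO3, CH2Cl2) of F9 comes back to the route at aldehyde 22.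

**Further compounds**
F1 | step 2 | heptanedial | O=CCCCCCC=O
F2 | step 2 | (2S,6S)‑2,6‑bis[(phenylsulfonyl)methyl]heptanedial | O=C[C@@H](CS(=O)(=O)c1ccccc1)CCC[C@H](CS(=O)(=O)c1ccccc1)C=O
F3 | step 2 | (2S,6S)‑2,6‑bis[(phenylsulfonyl)methyl]heptane‑1,7‑diol | OC[C@@H](CS(=O)(=O)c1ccccc1)CCC[C@H](CS(=O)(=O)c1ccccc1)CO
F4 | step 3 | (2S,6S)‑1,7‑dihydroxy‑2,6‑dimethylheptan‑4‑one | OC[C@@H](C)CC(=O)C[C@H](C)CO
F5 | step 3 | (2S,6S)‑4‑hydrazinylidene‑2,6‑dimethylheptane‑1,7‑diol | OC[C@@H](C)CC(=NN)C[C@H](C)CO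
F6 | step 9 | (2S,6S)‑2,6‑dimethyl‑7‑[(1‑phenyl‑1H‑tetrazol‑5‑yl)sulfanyl]heptan‑1‑ol | OC[C@@H](C)CCC[C@H](C)CSc1nnnn1-c1ccccc1
F7 | step 9 | (2S,6S)‑2,6‑dimethyl‑7‑[(1‑phenyl‑1H‑tetrazol‑5‑yl)sulfonyl]heptan‑1‑ol | OC[C@@H](C)CCC[C@H](C)CS(=O)(=O)c1nnnn1-c1ccccc1
F8 | step 9 | (2E)‑6‑(furan‑3‑yl)‑3‑methylhex‑2‑enal | O=C/C=C(\C)CCCc1ccoc1
F9 | step 9 | (2S,6S,7E,9E)‑13‑(furan‑3‑yl)‑2,6,10‑trimethyltrideca‑7,9‑dien‑1‑ol | OC[C@@H](C)CCC[C@H](C)/C=C/C=C(\C)CCCc1ccoc1
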